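The rate constants are made up, and the outcome is calculated.

At early times the split between the two reagent routes in each flask goes with how much reagent stands beside the starting material.

the same everywhere: protic impurity 0.960 mM; time 6.0 min

|  | starting material | reagent | remark |
|---|---|---|---|
| theta | 48 mM | 24.0 mM (fed, over 5.0 min) | all else is in the flask from the start; the feed brings no volume worth counting |
| beta | 48 mM (fed, over 5.0 min) | 24.0 mM | all else is in the flask from the start; the feed brings no volume worth counting |
| gamma | 48 mM | 24.0 mM | everything together at the start |

    starting material + protic impurity → quenched substrate (k1 = 24 L mol⁻¹ s⁻¹)
    target ⇌ isomer of the product (K2 = 1.2, k2 = 0.074 s⁻¹)
    2 starting material → self-condensation product (k3 = 4.3 × 10⁻⁴ L mol⁻¹ s⁻¹)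
    starting material + 2 reagent → side product (k4 = 100 L² mol⁻² s⁻¹)
    starting material + reagent → target (k5 = 0.65 L mol⁻¹ s⁻¹)

- percent here means starting material units held: one self-condensation product counts as two
- two of one species on the left: rate k times its square, two consumed each time
- run time (theta): 6.0 min

* the best flask by share of target in target plus side product; "all alike" if 1.5 percentage points covers them all (theta / beta / gamma / all alike)
* share of target in target plus side product at the end, theta
* share of target in target plus side product at the end, beta
* share of target in target plus side product at the end, gamma

1. Both routes are first order in starting material, so side product formed per target formed is c(reagent) over a crossover level. I define the crossover level as the target rate constant over the side-product rate constant, the reagent concentration at which the two routes run equally: 6.50 mM. It is a selectivity factor in concentration units.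

2. Because target and isomer relax in 0.0852 min, short against 6.0 min, I let target keep 45.5% of what forms.

3. One end is the whole reagent charge present at the start. Integrating the split from that charge down to zero, with two reagent per side product, gives target plus isomer of 3.25 mM times ln(1 + 2c(reagent)/crossover), which is 6.91 mM. The remaining reagent makes 8.54 mM of side product, so the share is 26.9%. I take gamma as this end, and beta with it, since the ratio holds no starting material.

4. The other end is reagent far below crossover, where the share tends to 100%.

5. Theta lies between. As an estimate I set the feed equal to consumption by both routes, and I take c(starting material) as 36.0 mM. That gives a reagent level of 2.08 mM, below crossover, so the share is 58.6%.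

6. The forecast says theta, with 60%, 26.7% and 26.7%, because “only feeding the reagent keeps it low”. My theta figure stands just under its own, and my figure for gamma and beta just over its own.

7. The simulation gives 61.3%, 26.7% and 26.9%, best theta. Theta's side product over target plus isomer, times crossover, reads as a mean reagent level of 1.87 mM. Now I feed 41 mM of reagent into a flask like theta. Starting material at 27.5 mM gives a level of 3.62 mM and a share of 45.0%. That flask gives 49.2%.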